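The numbers in the tables come from a simulation from invented constants, noise included.

**Early times.** In the dawn run at 12.0 min, the substrate has lost 38.8% of its charge, and bis adduct, far less than that loss at 2.5%, trails behind. So I read a first coupling of substrate with coupling partner, followed by a slower second one.

| flask | substrate | coupling partner | temperature | remark | time |
|---|---|---|---|---|---|
| dawn | 0.40 M | 0.25 M | 35 °C | run made earlier |  |
| midnight | 0.40 M | 1.2 M | 68 °C | run made earlier |  |
| spring | 0.31 M | 0.80 M | 35 °C | run made earlier |  |
| violet | 0.60 M | 0.800 M | 65 °C |  | 40 min |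
| blue | 0.40 M | 0.800 M | 50 °C |  | 40 min |
| ochre | 0.10 M | 0.400 M | 20 °C |  | 40 min |
| red | 0.40 M | 0.200 M | 80 °C |  | 40 min |

- dawn (time / min: bis adduct / %, substrate / %): 5.00: 0.2, 77.2; 8.00: 2.0, 69.1; 12.0: 2.5, 61.2; 20.0: 3.8, 54.2; 30.0: 7.0, 48.9; 60.0: 6.5, 44.3
- midnight (time / min: bis adduct / %, substrate / %): 2.00: 79.8, 0.1; 4.00: 93.0, 1.6; 6.00: 98.2, 0.4; 8.00: 97.9, 1.7; 10.0: 97.5, 0.5; 12.0: 99.9, 0
- spring (time / min: bis adduct / %, substrate / %): 12.0: 25.7, 16.3; 25.0: 51.7, 4.5; 30.0: 56.0, 2.7; 50.0: 73.9, 1.0; 60.0: 81.1, 0.7

(each reading ± 1 percentage point)

- the flasks by amount of bis adduct, in percent of the substrate charged, highest first, at 40 min (violet / blue / ochre / red)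
- the amount of bis adduct, in percent of the substrate charged of the flask you put first, at 40 min
- the amount of bis adduct, in percent of the substrate charged of the flask you put last, at 40 min

- the numbers in the tables scatter by 1 percentage point (one standard deviation)

**The budget.** For red, c(coupling partner)/c(substrate) as charged gives 50.0%, and I call this ratio the partner budget. I take each substrate lost to cost one partner and each bis adduct a second, so where the partner is the limiting reagent and used up, bis adduct equals budget minus substrate lost. The dawn run tests this: its budget is 62.5%, and at 60.0 min loss plus bis adduct reads 62.2%, within the scatter.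

**Red estimate.** Red has the smallest budget of the four flasks, so I put it last. Bis adduct there is a small correction to the loss. At its last reading, the dawn run shows bis adduct as 11.7% of the substrate lost. Carrying that share to red, the loss is the budget divided by one plus the share, 44.8%, which leaves 5.23% of bis adduct. The weak link is the share, read at 35 °C and carried to 80 °C. For the top of the order I have no figure of my own.

**Forecast.** Resting on the dawn finding "substrate lost plus bis adduct formed accounts for all" the charged partner, the forecast gives blue > violet > ochre > red, with 84% for blue and 5.5% for red, above my 5.23%.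

**Result.** The flasks give blue > violet > ochre > red, with blue at 84.0% and red at 0.340%.

    substrate + coupling partner → first product (k = 0.0177 L mol⁻¹ s⁻¹, Ea = 76.0 kJ mol⁻¹)
    coupling partner + first product → bis adduct (k = 0.00576 L mol⁻¹ s⁻¹, Ea = 74.0 kJ mol⁻¹)
    substrate + bis adduct → side product (k = 3.66 × 10⁻⁴ L mol⁻¹ s⁻¹, Ea = 84.0 kJ mol⁻¹)
    (constants at 50 °C)

**Neighbour.** Red keeps 50% of its substrate and 0% of its partner, so its loss comes close to its budget of 50.0%, where I took 44.8%. Side product, counted as two, holds one partner per substrate, so the balance stands with it in the flask, and the gap between budget and loss is the 0.340% of bis adduct that red holds at 40.0 min. The same flask with 0.16 M of substrate has a budget of 125%, and at 40.0 min it keeps 5.0% of its substrate and 0% of its partner. Budget minus loss gives 30.0%, and that flask holds 30.0% of bis adduct.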